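The seven-membered ring (ring B) is cut at C7–C8 and C1–C10. Seen from the C7 methylene, ring B (C1, C5–C10) hides a 1,4-diene, C8=C9 plus the enol level of C5=C6, and its far edge C1–C10 carries two adjacent stereocentres, one quaternary. A single operation, carbenoid cyclopropanation of an enol ether followed in the same flask by a divinylcyclopropane Cope rearrangement, forms both bonds, closes ring B and sets C1 and C10. Its precursors are a cross-conjugated 2-(1-ethoxyvinyl)cyclopentenone (five-membered ring A with C6 and C7) and an (E)-4-siloxyvinyl diazoacetate (C8–C10 and the future C8 methyl). The vinylogous ester so formed is then transposed, and C4, C5 and C6 are relayed from one reagent-controlled reduction.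

Key step: step 4

Remark on locants: C1–C10 are route locants of the bicyclo[5.3.0]decane core (C1 quaternary fusion carbon with methyl, C2, C3, C4 isopropyl-bearing carbon, C5 fusion CH, C6 acyloxy carbon, C7, C8 methyl-bearing alkene carbon, C9, C10 carbinol). Ring A is C1–C5 and ring B is C1, C5–C10. β is the face of the C1 methyl and α the other face. The target is 1β-methyl, 4β-OH, 4α-isopropyl, 5αH, 6α-O, 10α-OH.

Remark on the partners of the key step: the ethyl enol ether, the silyl enol ether and the methyl ester are kept. The ethoxy group is retained on purpose, because the vinylogous ester it leaves behind is consumed by a planned carbonyl transposition (step 5), not by a hydrolysis that would have to spare a tertiary allylic carbinol.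

Assumption: the sense of induction of Rh2(DOSP)4 (dirhodium tetrakis[N-(4-dodecylbenzenesulfonyl)prolinate]) with the new carbenoid is taken to follow that known for styryl- and aryldiazoacetates. On that basis the S ligand is chosen; the R ligand would replace it with no other change if the sense proved opposite.

Step 1
Reactants: 1 2-bromo-3-methylcyclopent-2-en-1-one; 2 tributyl(1-ethoxyvinyl)stannane
Product: 3 2-(1-ethoxyvinyl)-3-methylcyclopent-2-en-1-one
Conditions: Pd(PPh3)4 (5 mol %), CuI (10 mol %), DMF, 70 °C
Reagents that add atoms: none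
Why: Stille cross-coupling: zerovalent palladium inserts into the C–Br bond of the α-bromoenone and CuI speeds transfer of the 1-ethoxyvinyl group from tin, a reliable reaction for α-haloenones that leaves the acid-labile enol ether intact under neutral conditions.

Step 2
Reactants: 4 methyl diazoacetate; 5 (tert-butyldimethylsilyloxy)acetaldehyde
Product: 6 methyl 4-(tert-butyldimethylsilyloxy)-2-diazo-3-hydroxybutanoate (racemic)
Conditions: DBU (10 mol %), MeCN, 0 °C to rt
Reagents that add atoms: none
Why: Base-catalysed aldol-type addition of the acidic C–H of a diazoacetate to an aldehyde is a standard route to β-hydroxy-α-diazo esters and keeps the diazo group; the new carbinol centre is racemic and is removed in step 3.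

Step 3
Reactants: 6 methyl 4-(tert-butyldimethylsilyloxy)-2-diazo-3-hydroxybutanoate
Product: 8 methyl (E)-4-(tert-butyldimethylsilyloxy)-2-diazobut-3-enoate, via dichlorophosphate ester 7 (not isolated)
Conditions: POCl3, Et3N, CH2Cl2, 0 °C to rt
Reagents that add atoms: none
Why: Dehydration of a β-hydroxy-α-diazo ester by phosphorylation and amine-promoted E2 elimination can only run toward C4 because C2 bears no hydrogen, and should give the conjugated enol ether with the less crowded E geometry that step 4 requires.

Step 4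
Reactants: 3 2-(1-ethoxyvinyl)-3-methylcyclopent-2-en-1-one; 8 methyl (E)-4-(tert-butyldimethylsilyloxy)-2-diazobut-3-enoate
Product: 10 methyl 6-ethoxy-1β-methyl-4-oxo-10α-(tert-butyldimethylsilyloxy)bicyclo[5.3.0]deca-5,8-diene-8-carboxylate, via cis-divinylcyclopropane 9 (not isolated)
Conditions: Rh2(S-DOSP)4 (2 mol %), hexanes, −40 °C, 8 added over 3 h to 3 (2 equiv); then 65 °C
Reagents that add atoms: none
Why: Proposed new method: loss of N2 from 8 at the catalyst gives a divalent-rhodium donor/acceptor vinylcarbenoid that should add to the electron-rich 1,1-disubstituted enol ether C6=C7 of 3 (new bonds C7–C8 and C6–C8) with the siloxyvinyl donor cis to the cyclopentenone, and the cis-divinylcyclopropane 9 then undergoes a Cope rearrangement (C1–C10 formed, C6–C8 broken); the closest known reaction type is the tandem cyclopropanation/Cope rearrangement (formal [4+3] cycloaddition) of vinyldiazoacetates with 2-oxygenated dienes under chiral dirhodium tetraprolinates, which has not been shown for a 4-siloxy-substituted vinylcarbenoid. The three-membered ring closes by concerted [2+1] carbenoid addition and the seven-membered ring by a [3,3]-sigmatropic shift through the boat transition state that a cis-divinylcyclopropane must adopt, driven by release of cyclopropane strain. C1 and C10 are set together: their absolute configuration is relayed from the two cyclopropane centres fixed by the prolinate ligands, and their relative configuration follows from the boat, in which the (E)-enol ether holds the C10 oxygen outside and the ring constraint of the enone holds the C1 methyl inside, so methyl and siloxy end up trans. The step needs chemoselectivity for the enol ether over the electron-poor tetrasubstituted alkene C5=C1 and over the enol ether of a second molecule of 8, which the donor oxygen on C6, the conjugation of C5=C1 to the ketone, excess diene and slow addition of 8 should secure; it also needs cis diastereoselectivity in the cyclopropanation, which donor/acceptor carbenoids give because the charge-stabilising alkene substituent sits next to the donor group. Because the inside methyl slows the sigmatropic step, gentle heating after the addition is planned.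

Step 5
Reactants: 10 methyl 6-ethoxy-1β-methyl-4-oxo-10α-(tert-butyldimethylsilyloxy)bicyclo[5.3.0]deca-5,8-diene-8-carboxylate
Product: 12 methyl 4-isopropyl-1β-methyl-6-oxo-10α-(tert-butyldimethylsilyloxy)bicyclo[5.3.0]deca-4,8-diene-8-carboxylate, via tertiary carbinol 11 (not isolated)
Conditions: i-PrMgCl, CeCl3, THF, −78 °C; then 1 M HCl, THF, 0 °C
Reagents that add atoms: isopropylmagnesium chloride, CC(C)[Mg]Cl; water, O
Why: Stork–Danheiser transposition: i-PrCeCl2 adds 1,2 to the vinylogous-ester carbonyl C4 faster than to the enoate and, because aqueous acid then ionises the tertiary allylic carbinol and hydrolyses the ethoxy-stabilised cation at C6, the carbonyl moves to C6 and the isopropyl group ends on the C4=C5 double bond, so the face of the addition does not matter.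

Step 6
Reactants: 12 methyl 4-isopropyl-1β-methyl-6-oxo-10α-(tert-butyldimethylsilyloxy)bicyclo[5.3.0]deca-4,8-diene-8-carboxylate
Product: 13 methyl 6β-hydroxy-4-isopropyl-1β-methyl-10α-(tert-butyldimethylsilyloxy)bicyclo[5.3.0]deca-4,8-diene-8-carboxylate
Conditions: (S)-2-methyl-CBS-oxazaborolidine (20 mol %), catecholborane, toluene, −78 °C
Reagents that add atoms: none
Why: Corey–Bakshi–Shibata reduction: the oxazaborolidine distinguishes the fully substituted alkenyl carbon C5 (large) from the C7 methylene (small) and, with the S catalyst, should deliver hydride to the α face of C6 to give the 6β (6R) allylic alcohol under reagent control, while catecholborane spares the enoate.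

Step 7
Reactants: 13 methyl 6β-hydroxy-4-isopropyl-1β-methyl-10α-(tert-butyldimethylsilyloxy)bicyclo[5.3.0]deca-4,8-diene-8-carboxylate
Product: 14 methyl 4β,5β-epoxy-6β-hydroxy-4α-isopropyl-1β-methyl-10α-(tert-butyldimethylsilyloxy)bicyclo[5.3.0]dec-8-ene-8-carboxylate
Conditions: VO(acac)2 (5 mol %), t-BuOOH, toluene, 0 °C to rt
Reagents that add atoms: tert-butyl hydroperoxide, CC(C)(C)OO
Why: Hydroxyl-directed epoxidation: the vanadate ester of the C6 alcohol delivers the peroxide oxygen to the tetrasubstituted allylic alkene C4=C5 on the face of the hydroxyl, which sets the C4–O bond β, and the electron-poor enoate alkene is not attacked.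

Step 8
Reactants: 14 methyl 4β,5β-epoxy-6β-hydroxy-4α-isopropyl-1β-methyl-10α-(tert-butyldimethylsilyloxy)bicyclo[5.3.0]dec-8-ene-8-carboxylate
Product: 17 methyl 4β-hydroxy-4α-isopropyl-1β-methyl-6-oxo-10α-(tert-butyldimethylsilyloxy)-5αH-bicyclo[5.3.0]dec-8-ene-8-carboxylate, via epoxy trimethylsilyl ether 15 (not isolated), via trimethylsilyloxy ketone 16 (not isolated)
Conditions: TMSOTf, i-Pr2NEt, CH2Cl2, −78 to −40 °C; then citric acid, MeOH, 0 °C
Reagents that add atoms: none
Why: Semipinacol rearrangement of a 2,3-epoxy silyl ether with 1,2-hydride shift (the non-aldol aldol process): silyl triflate activates the epoxide oxygen, the C6–H bond held anti-periplanar to the C5–O bond in the cis-epoxy silyl ether migrates to C5 with inversion while the silyloxy oxygen turns C6 into the ketone, so H5 arrives on the α face (trans ring fusion) and the C4 oxygen stays β, and mild acid then frees the tertiary alcohol.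

Step 9
Reactants: 17 methyl 4β-hydroxy-4α-isopropyl-1β-methyl-6-oxo-10α-(tert-butyldimethylsilyloxy)-5αH-bicyclo[5.3.0]dec-8-ene-8-carboxylate
Product: 18 methyl 4β,6α-dihydroxy-4α-isopropyl-1β-methyl-10α-(tert-butyldimethylsilyloxy)-5αH-bicyclo[5.3.0]dec-8-ene-8-carboxylate
Conditions: Me4NBH(OAc)3, MeCN–AcOH, −30 °C
Reagents that add atoms: none
Why: Evans–Saksena reduction: the C4 hydroxyl binds the triacetoxyborohydride and hydride is delivered intramolecularly through a six-membered transition state to the β face of the C6 ketone, which should give the anti-1,3-diol with the 6α hydroxyl.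

Step 10
Reactants: 18 methyl 4β,6α-dihydroxy-4α-isopropyl-1β-methyl-10α-(tert-butyldimethylsilyloxy)-5αH-bicyclo[5.3.0]dec-8-ene-8-carboxylate
Product: 19 8-(hydroxymethyl)-4α-isopropyl-1β-methyl-10α-(tert-butyldimethylsilyloxy)-5αH-bicyclo[5.3.0]dec-8-ene-4β,6α-diol
Conditions: i-Bu2AlH, CH2Cl2, −78 °C; aqueous sodium potassium tartrate
Reagents that add atoms: none
Why: Hydride reduction of a conjugated ester: i-Bu2AlH at low temperature reduces the enoate by 1,2-addition to the primary allylic alcohol after deprotonating the two hydroxyls and does not touch the silyl ether or the alkene.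

Step 11
Reactants: 19 8-(hydroxymethyl)-4α-isopropyl-1β-methyl-10α-(tert-butyldimethylsilyloxy)-5αH-bicyclo[5.3.0]dec-8-ene-4β,6α-diol
Product: 21 4α-isopropyl-1β,8-dimethyl-10α-(tert-butyldimethylsilyloxy)-5αH-bicyclo[5.3.0]dec-8-ene-4β,6α-diol, via allylic chloride 20 (not isolated)
Conditions: NCS, Me2S, CH2Cl2, −20 °C; then LiEt3BH, THF, 0 °C
Reagents that add atoms: none
Why: Corey–Kim chlorination converts only the primary allylic alcohol into the chloride in the presence of the hindered secondary and the tertiary hydroxyl, and LiEt3BH then replaces chloride by hydride in a direct SN2 displacement, which gives the C8 methyl group without allylic transposition.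

Step 12
Reactants: 21 4α-isopropyl-1β,8-dimethyl-10α-(tert-butyldimethylsilyloxy)-5αH-bicyclo[5.3.0]dec-8-ene-4β,6α-diol; 22 4-methoxybenzoyl chloride
Product: 23 4β-hydroxy-4α-isopropyl-1β,8-dimethyl-10α-(tert-butyldimethylsilyloxy)-5αH-bicyclo[5.3.0]dec-8-en-6α-yl 4-methoxybenzoate
Conditions: DMAP, pyridine, CH2Cl2, 0 °C to rt
Reagents that add atoms: none
Why: DMAP-catalysed acylation (nucleophilic catalysis) esterifies the secondary C6 hydroxyl with the acid chloride, and the tertiary C4 hydroxyl is too hindered to react.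

Step 13
Reactants: 23 4β-hydroxy-4α-isopropyl-1β,8-dimethyl-10α-(tert-butyldimethylsilyloxy)-5αH-bicyclo[5.3.0]dec-8-en-6α-yl 4-methoxybenzoate
Product: 24 4β,10α-dihydroxy-4α-isopropyl-1β,8-dimethyl-5αH-bicyclo[5.3.0]dec-8-en-6α-yl 4-methoxybenzoate (CNP0211568.1)
Conditions: Bu4NF, AcOH, THF, 0 °C to rt
Reagents that add atoms: none
Why: Fluoride-mediated desilylation cleaves the C10 silyl ether through the strong Si–F bond, and acetic acid buffering keeps the liberated alkoxide from attacking the aryl ester.

Compound list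

1 | 2-bromo-3-methylcyclopent-2-en-1-one | CC1=C(Br)C(=O)CC1 | starting material
2 | tributyl(1-ethoxyvinyl)stannane | CCCC[Sn](CCCC)(CCCC)C(=C)OCC | starting material
3 | 2-(1-ethoxyvinyl)-3-methylcyclopent-2-en-1-one | CCOC(=C)C1=C(C)CCC1=O | intermediate
4 | methyl diazoacetate | COC(=O)C=[N+]=[N-] | starting material
5 | (tert-butyldimethylsilyloxy)acetaldehyde | CC(C)(C)[Si](C)(C)OCC=O | starting material
6 | methyl 4-(tert-butyldimethylsilyloxy)-2-diazo-3-hydroxybutanoate (racemic) | COC(=O)C(=[N+]=[N-])C(O)CO[Si](C)(C)C(C)(C)C | intermediate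
7 | methyl 4-(tert-butyldimethylsilyloxy)-2-diazo-3-(dichlorophosphoryloxy)butanoate (racemic) | COC(=O)C(=[N+]=[N-])C(OP(=O)(Cl)Cl)CO[Si](C)(C)C(C)(C)C | intermediate
8 | methyl (E)-4-(tert-butyldimethylsilyloxy)-2-diazobut-3-enoate | COC(=O)C(=[N+]=[N-])/C=C/O[Si](C)(C)C(C)(C)C | intermediate
9 | methyl (1S,2R)-1-[(E)-2-(tert-butyldimethylsilyloxy)vinyl]-2-ethoxy-2-(2-methyl-5-oxocyclopent-1-en-1-yl)cyclopropane-1-carboxylate, siloxyvinyl cis to cyclopentenyl | COC(=O)[C@]1(/C=C/O[Si](C)(C)C(C)(C)C)C[C@@]1(OCC)C2=C(C)CCC2=O | intermediate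
10 | methyl 6-ethoxy-1β-methyl-4-oxo-10α-(tert-butyldimethylsilyloxy)bicyclo[5.3.0]deca-5,8-diene-8-carboxylate | CCOC1=C2C(=O)CC[C@]2(C)[C@H](O[Si](C)(C)C(C)(C)C)C=C(C(=O)OC)C1 | intermediate
11 | methyl 6-ethoxy-4-hydroxy-4-isopropyl-1β-methyl-10α-(tert-butyldimethylsilyloxy)bicyclo[5.3.0]deca-5,8-diene-8-carboxylate (either C4 epimer, present as its alkoxide) | CCOC1=C2C(O)(C(C)C)CC[C@]2(C)[C@H](O[Si](C)(C)C(C)(C)C)C=C(C(=O)OC)C1 | intermediate
12 | methyl 4-isopropyl-1β-methyl-6-oxo-10α-(tert-butyldimethylsilyloxy)bicyclo[5.3.0]deca-4,8-diene-8-carboxylate | O=C1CC(C(=O)OC)=C[C@@H](O[Si](C)(C)C(C)(C)C)[C@@]2(C)CCC(C(C)C)=C12 | intermediate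
13 | methyl 6β-hydroxy-4-isopropyl-1β-methyl-10α-(tert-butyldimethylsilyloxy)bicyclo[5.3.0]deca-4,8-diene-8-carboxylate | O[C@@H]1CC(C(=O)OC)=C[C@@H](O[Si](C)(C)C(C)(C)C)[C@@]2(C)CCC(C(C)C)=C12 | intermediate
14 | methyl 4β,5β-epoxy-6β-hydroxy-4α-isopropyl-1β-methyl-10α-(tert-butyldimethylsilyloxy)bicyclo[5.3.0]dec-8-ene-8-carboxylate | O[C@@H]1CC(C(=O)OC)=C[C@@H](O[Si](C)(C)C(C)(C)C)[C@@]2(C)CC[C@]3(C(C)C)O[C@]123 | intermediate
15 | 6-O-trimethylsilyl ether of 14 | C[Si](C)(C)O[C@@H]1CC(C(=O)OC)=C[C@@H](O[Si](C)(C)C(C)(C)C)[C@@]2(C)CC[C@]3(C(C)C)O[C@]123 | intermediate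
16 | methyl 4α-isopropyl-1β-methyl-6-oxo-10α-(tert-butyldimethylsilyloxy)-4β-(trimethylsilyloxy)-5αH-bicyclo[5.3.0]dec-8-ene-8-carboxylate | O=C1CC(C(=O)OC)=C[C@@H](O[Si](C)(C)C(C)(C)C)[C@@]2(C)CC[C@@](O[Si](C)(C)C)(C(C)C)[C@H]12 | intermediate
17 | methyl 4β-hydroxy-4α-isopropyl-1β-methyl-6-oxo-10α-(tert-butyldimethylsilyloxy)-5αH-bicyclo[5.3.0]dec-8-ene-8-carboxylate | O=C1CC(C(=O)OC)=C[C@@H](O[Si](C)(C)C(C)(C)C)[C@@]2(C)CC[C@@](O)(C(C)C)[C@H]12 | intermediate
18 | methyl 4β,6α-dihydroxy-4α-isopropyl-1β-methyl-10α-(tert-butyldimethylsilyloxy)-5αH-bicyclo[5.3.0]dec-8-ene-8-carboxylate | O[C@H]1CC(C(=O)OC)=C[C@@H](O[Si](C)(C)C(C)(C)C)[C@@]2(C)CC[C@@](O)(C(C)C)[C@H]12 | intermediate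
19 | 8-(hydroxymethyl)-4α-isopropyl-1β-methyl-10α-(tert-butyldimethylsilyloxy)-5αH-bicyclo[5.3.0]dec-8-ene-4β,6α-diol | O[C@H]1CC(CO)=C[C@@H](O[Si](C)(C)C(C)(C)C)[C@@]2(C)CC[C@@](O)(C(C)C)[C@H]12 | intermediate
20 | 8-(chloromethyl)-4α-isopropyl-1β-methyl-10α-(tert-butyldimethylsilyloxy)-5αH-bicyclo[5.3.0]dec-8-ene-4β,6α-diol | O[C@H]1CC(CCl)=C[C@@H](O[Si](C)(C)C(C)(C)C)[C@@]2(C)CC[C@@](O)(C(C)C)[C@H]12 | intermediate
21 | 4α-isopropyl-1β,8-dimethyl-10α-(tert-butyldimethylsilyloxy)-5αH-bicyclo[5.3.0]dec-8-ene-4β,6α-diol | O[C@H]1CC(C)=C[C@@H](O[Si](C)(C)C(C)(C)C)[C@@]2(C)CC[C@@](O)(C(C)C)[C@H]12 | intermediate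
22 | 4-methoxybenzoyl chloride | COc1ccc(C(=O)Cl)cc1 | starting material
23 | 4β-hydroxy-4α-isopropyl-1β,8-dimethyl-10α-(tert-butyldimethylsilyloxy)-5αH-bicyclo[5.3.0]dec-8-en-6α-yl 4-methoxybenzoate | COc1ccc(C(=O)O[C@H]2CC(C)=C[C@@H](O[Si](C)(C)C(C)(C)C)[C@@]3(C)CC[C@@](O)(C(C)C)[C@H]23)cc1 | intermediate
24 | 4β,10α-dihydroxy-4α-isopropyl-1β,8-dimethyl-5αH-bicyclo[5.3.0]dec-8-en-6α-yl 4-methoxybenzoate, (1S,4R,5S,6S,10R) in the route locants | COc1ccc(C(=O)O[C@H]2CC(C)=C[C@@H](O)[C@@]3(C)CC[C@@](O)(C(C)C)[C@H]23)cc1 | target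

Total step count: 13. Longest linear sequence: 12 steps (4 and 5 through 6, 8, 10 to 24; the branch through 3 is one step shorter).

Steps most likely to fail

First, step 4. The carbenoid may be consumed by the enol ether of a second molecule of 8, the donor–acceptor cyclopropane may open to a zwitterion and close to a five-membered ring, the rearrangement may stall because the C1 methyl sits inside the boat, or the siloxy substituent may erode enantioselection. The fallback uses known reactions only, sets out from 3 and returns at 10. The enol ether of 3 is cyclopropanated under the same catalyst with an alkynyldiazoacetate, methyl 2-diazo-4-(trimethylsilyl)but-3-ynoate F1, a donor/acceptor diazo class with established behaviour, to give the cis alkynylcyclopropane F2. K2CO3 in MeOH removes the C-silyl group and gives the terminal alkyne F3. Anti-Markovnikov hydroboration with Cy2BH and oxidation with NaBO3·4H2O gives the aldehyde F4. TBSCl, NaI and Et3N in MeCN convert F4 into its silyl enol ethers, the E isomer being 9 and the Z isomer F5. Heating in toluene rearranges only 9, since F5 would need both the methyl and the siloxy group inside the boat, and gives 10.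

Second, step 8. The activated epoxide may open at C4 instead of C5 and then eliminate, or the ring carbon C7 may migrate in place of hydride and contract ring B. The fallback sets out from 14 and returns at 17. Dess–Martin periodinane oxidises the C6 alcohol to the α,β-epoxy ketone F6. SmI2 in THF–MeOH at −90 °C cleaves the C5–O bond reductively, a standard route from epoxy ketones to β-hydroxy ketones, and the resulting enolate is protonated at C5. The chelated samarium alkoxide on the β face should steer methanol to the α face, though this is less secure than the hydride shift. The product is 17.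

Third, step 6. Facial selectivity may be poor if the inherent bias of the ketone, which probably favours hydride attack on the β face, opposes the catalyst. The fallback sets out from 12 and returns at 13. Luche reduction (NaBH4, CeCl3·7H2O, MeOH) is expected to give mainly the 6α alcohol F7. Mitsunobu inversion with 4-nitrobenzoic acid, PPh3 and diisopropyl azodicarboxylate gives the 6β ester F8, and K2CO3 in MeOH releases 13.

Further compounds

F1 | step 4 | methyl 2-diazo-4-(trimethylsilyl)but-3-ynoate | COC(=O)C(=[N+]=[N-])C#C[Si](C)(C)C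
F2 | step 4 | methyl 2-ethoxy-2-(2-methyl-5-oxocyclopent-1-en-1-yl)-1-[(trimethylsilyl)ethynyl]cyclopropane-1-carboxylate, alkynyl cis to cyclopentenyl | COC(=O)[C@]1(C#C[Si](C)(C)C)C[C@@]1(OCC)C2=C(C)CCC2=O
F3 | step 4 | methyl 2-ethoxy-1-ethynyl-2-(2-methyl-5-oxocyclopent-1-en-1-yl)cyclopropane-1-carboxylate, ethynyl cis to cyclopentenyl | COC(=O)[C@]1(C#C)C[C@@]1(OCC)C2=C(C)CCC2=O
F4 | step 4 | methyl 2-ethoxy-2-(2-methyl-5-oxocyclopent-1-en-1-yl)-1-(2-oxoethyl)cyclopropane-1-carboxylate, oxoethyl cis to cyclopentenyl | COC(=O)[C@]1(CC=O)C[C@@]1(OCC)C2=C(C)CCC2=O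
F5 | step 4 | (Z)-enol ether isomer of 9 | COC(=O)[C@]1(/C=C\O[Si](C)(C)C(C)(C)C)C[C@@]1(OCC)C2=C(C)CCC2=O
F6 | step 8 | methyl 4β,5β-epoxy-4α-isopropyl-1β-methyl-6-oxo-10α-(tert-butyldimethylsilyloxy)bicyclo[5.3.0]dec-8-ene-8-carboxylate | O=C1CC(C(=O)OC)=C[C@@H](O[Si](C)(C)C(C)(C)C)[C@@]2(C)CC[C@]3(C(C)C)O[C@]123
F7 | step 6 | methyl 6α-hydroxy-4-isopropyl-1β-methyl-10α-(tert-butyldimethylsilyloxy)bicyclo[5.3.0]deca-4,8-diene-8-carboxylate | O[C@H]1CC(C(=O)OC)=C[C@@H](O[Si](C)(C)C(C)(C)C)[C@@]2(C)CCC(C(C)C)=C12
F8 | step 6 | methyl 4-isopropyl-1β-methyl-6β-(4-nitrobenzoyloxy)-10α-(tert-butyldimethylsilyloxy)bicyclo[5.3.0]deca-4,8-diene-8-carboxylate | O=C(O[C@@H]1CC(C(=O)OC)=C[C@@H](O[Si](C)(C)C(C)(C)C)[C@@]2(C)CCC(C(C)C)=C12)c3ccc(cc3)[N+](=O)[O-]
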